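**Retrosynthetic overview**
1. The target comes from triol 24 by acetylation; the triol comes from E-allylic alcohol 21 by Sharpless epoxidation and Payne rearrangement/hydroxide opening (C13 and C14 by reagent control). The side chain is grown from a C13 methyl ketone carried as a dioxolane.
2. Ring A is closed last by a [3+3] annulation that makes C3–C4 and C1=C10 together: an ester enolate at C4 opens cyclopropyltriphenylphosphonium bromide, and the ylide so formed olefinates the C10 ketone.
3. Enabling feature: C4 (α to the C18 ester) and the alkene carbon C10 are 1,3-related through C5. A temporary C4–C10 bond (donor–acceptor cyclopropane C4/C5/C10 fused to ring B, silyloxy on C10, ester on C4) therefore masks the C4 enolate and the C10 ketone at once, and the C3–C2–C1 unit (CH2–CH2–CH=) maps onto the three-membered ring of the phosphonium salt.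
4. Ring B comes from 2-methylcyclohex-2-enone: asymmetric conjugate addition (C8), Mukaiyama–Michael addition (quaternary C9), then carbene addition to the C10 enol ether (C5).
5. Ring order: ring B (purchased) → temporary cyclopropane on C5/C10 → ring A.

Key step: step 8

Remark: halimane-type numbering is used (C4 carries CH3/CO2Me, C5 the ring-fusion H, C8 and C9 the ring-B methyl groups, C1=C10 the alkene, C11–C16 the side chain, C18 the ester carbon); the target is taken as the 4R,5R,8R,9S,13S,14R isomer drawn, and the ligand enantiomer in step 1 is the one that delivers 8R.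

Step 1
Reactants: 1 2-methylcyclohex-2-en-1-one
Product: 3 trimethyl{[(3R)-2,3-dimethylcyclohex-1-en-1-yl]oxy}silane, via dimethylaluminium enolate 2 (not isolated)
Conditions: AlMe3, CuTC (copper thiophene-2-carboxylate, CuO2CC4H3S, 2 mol %), chiral binaphthol-derived phosphoramidite ligand (4 mol %), Et2O, −30 °C; then Me3SiOTf, THF, −30 → 0 °C
Reagents that add atoms: trimethylaluminium, C[Al](C)C; trimethylsilyl trifluoromethanesulfonate, C[Si](C)(C)OS(=O)(=O)C(F)(F)F
Why: Copper-catalysed asymmetric conjugate addition of the methyl group to the α-substituted enone should set C8 under ligand control, and O-silylation of the aluminium enolate fixes the tetrasubstituted enol ether regiochemistry needed for C9.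

Step 2
Reactants: 3 trimethyl{[(3R)-2,3-dimethylcyclohex-1-en-1-yl]oxy}silane; 4 but-3-en-2-one (methyl vinyl ketone)
Product: 5 (2S,3R)-2,3-dimethyl-2-(3-oxobutyl)cyclohexan-1-one
Conditions: BF3·OEt2, iPrOH, CH2Cl2, −78 °C
Reagents that add atoms: none
Why: Mukaiyama–Michael addition of the silyl enol ether to the BF3-activated enone should build quaternary C9 with the new chain entering anti to the neighbouring C8 methyl group, which gives the cis relationship of the two ring methyl groups (the alcohol takes up the silyl group).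

Step 3
Reactants: 5 (2S,3R)-2,3-dimethyl-2-(3-oxobutyl)cyclohexan-1-one
Product: 6 (2S,3R)-2,3-dimethyl-2-[2-(2-methyl-1,3-dioxolan-2-yl)ethyl]cyclohexan-1-one
Conditions: Me3SiOCH2CH2OSiMe3, Me3SiOTf (cat.), CH2Cl2, −78 → −20 °C
Reagents that add atoms: 1,2-bis(trimethylsilyloxy)ethane, C[Si](C)(C)OCCO[Si](C)(C)C
Why: Silyl-triflate-catalysed dioxolane formation should occur only at the unhindered methyl ketone, because the ring ketone is flanked by the quaternary C9, and the aprotic low-temperature conditions avoid aldol cyclisation of the 1,5-diketone.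

Step 4
Reactants: 6 (2S,3R)-2,3-dimethyl-2-[2-(2-methyl-1,3-dioxolan-2-yl)ethyl]cyclohexan-1-one
Product: 8 tert-butyl({(5R,6S)-5,6-dimethyl-6-[2-(2-methyl-1,3-dioxolan-2-yl)ethyl]cyclohex-1-en-1-yl}oxy)dimethylsilane, via lithium enolate 7 (not isolated)
Conditions: LDA, THF, −78 °C; then tBuMe2SiCl, DMPU, −78 → 0 °C
Reagents that add atoms: tert-butyldimethylsilyl chloride, CC(C)(C)[Si](C)(C)Cl
Why: The ketone can enolise only toward C5 because C9 is quaternary, so deprotonation and O-silylation should give a single silyl enol ether (C10=C5).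

Step 5
Reactants: 9 glycine methyl ester hydrochloride
Product: 10 methyl diazoacetate
Conditions: NaNO2, H2SO4 (cat.), CH2Cl2/H2O, −5 °C
Reagents that add atoms: sodium nitrite, [Na+].[O-]N=O
Why: Diazotisation of the α-amino ester gives the α-diazo ester, which is extracted into the organic phase as it forms.

Step 6
Reactants: 8 tert-butyl({(5R,6S)-5,6-dimethyl-6-[2-(2-methyl-1,3-dioxolan-2-yl)ethyl]cyclohex-1-en-1-yl}oxy)dimethylsilane; 10 methyl diazoacetate
Product: 11 methyl (2S,3R)-1-(tert-butyldimethylsilyloxy)-2,3-dimethyl-2-[2-(2-methyl-1,3-dioxolan-2-yl)ethyl]bicyclo[4.1.0]heptane-7-carboxylate, cyclopropane on the ring-B face anti to the C2 (halimane C9) methyl group, mixture of epimers at the ester-bearing carbon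
Conditions: Cu(acac)2 (3 mol %), benzene, 80 °C, slow addition of 10
Reagents that add atoms: none
Why: Copper-carbenoid cyclopropanation of the electron-rich silyl enol ether makes the C4–C5 and the temporary C4–C10 bond; the carbene should add anti to the pseudoaxial C9 methyl group, which sets C5 (and C10), while the configuration at C4 is of no consequence.

Step 7
Reactants: 11 donor–acceptor cyclopropane ester
Product: 13 methyl 1-(tert-butyldimethylsilyloxy)-2,3,7-trimethyl-2-[2-(2-methyl-1,3-dioxolan-2-yl)ethyl]bicyclo[4.1.0]heptane-7-carboxylate (C4-methylated donor–acceptor cyclopropane), via lithium ester enolate 12 (not isolated)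
Conditions: LDA, THF, −78 °C; then MeI, −78 → −20 °C
Reagents that add atoms: iodomethane, CI
Why: The cyclopropane C–H α to the ester is the only acidic position, and C-methylation of the cyclopropyl ester enolate (a known alkylation of 2-siloxycyclopropanecarboxylates) installs C19; the configuration at C4 is erased in step 8.

Step 8
Reactants: 13 C4-methylated donor–acceptor cyclopropane; 14 cyclopropyltriphenylphosphonium bromide
Product: 17 methyl (1R,5S,6R,8aR)-1,5,6-trimethyl-5-[2-(2-methyl-1,3-dioxolan-2-yl)ethyl]-1,2,3,5,6,7,8,8a-octahydronaphthalene-1-carboxylate, via caesium ester enolate 15 (not isolated), via keto phosphorus ylide 16 (not isolated)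
Conditions: 14 (1.5 equiv), CsF (dried, 1.2 equiv, added last), 18-crown-6 (0.1 equiv), DMF, 25 → 70 °C
Reagents that add atoms: none
Why: Proposed new method: fluoride cleaves the Si–O bond of 13, the cyclopropanolate opens by retro-homoaldol cleavage of C4–C10 (strain release) to the caesium ester enolate 15 and the C10 ketone, 15 attacks a ring CH2 of the cyclopropylphosphonium salt (homo-Michael opening, second strain release, C3–C4 bond) to give ylide 16, and 16 olefinates the C10 ketone with loss of Ph3PO (C1=C10). The closest known reactions are the fluoride-triggered ring opening/Michael addition/intramolecular Wittig sequence of 2-siloxycyclopropanecarboxylates with vinylphosphonium salts, which gives cyclopentenes, and the cyclopentene annulation of stabilised enolates with cyclopropylphosphonium salts; here the three-carbon reagent and the 1,3-disposed enolate and ketone should give the six-membered ring instead. Ring A closes in the Wittig event by 6-exo-trig attack of the ylide carbon C1 on the ring ketone, so the alkene can only be C1=C10. C5 is inherited from the cyclopropane of step 6 (equatorial, also the thermodynamically preferred α-keto epimer), and C4 is set in the alkylation by 1,2-induction from C5: in the non-chelated caesium enolate the enolate unit should turn away from the C10 carbonyl dipole and the electrophile should enter on the face anti to C6, which places the ester cis to H5; this facial preference is the least secure element of the step. The step needs C-alkylation of 15 by ring opening to beat proton transfer from the α-C–H of 14; this should be secured by the poor acidity of that C–H (its ylide would be an exocyclic cyclopropylidene), by the roughly 27 kcal/mol released on ring opening, and by keeping 14 in excess while 15 is generated.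

Step 9
Reactants: 17 octalin ketal
Product: 18 methyl (1R,5S,6R,8aR)-1,5,6-trimethyl-5-(3-oxobutyl)-1,2,3,5,6,7,8,8a-octahydronaphthalene-1-carboxylate
Conditions: PPTS, acetone/H2O, 50 °C
Reagents that add atoms: water, O
Why: Mild acid-catalysed transketalisation/hydrolysis frees the C13 methyl ketone without protonating the hindered trisubstituted C1=C10 alkene.

Step 10
Reactants: 18 octalin methyl ketone; 19 triethyl phosphonoacetate
Product: 20 methyl (1R,5S,6R,8aR)-5-[(3E)-5-ethoxy-3-methyl-5-oxopent-3-en-1-yl]-1,5,6-trimethyl-1,2,3,5,6,7,8,8a-octahydronaphthalene-1-carboxylate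
Conditions: NaH, THF, 0 → 50 °C
Reagents that add atoms: none
Why: Horner–Wadsworth–Emmons olefination of the methyl ketone should favour the E-enoate (larger chain trans to the ester); the minor Z isomer is to be removed by chromatography at this stage.

Step 11
Reactants: 20 E-enoate diester
Product: 21 methyl (1R,5S,6R,8aR)-5-[(3E)-5-hydroxy-3-methylpent-3-en-1-yl]-1,5,6-trimethyl-1,2,3,5,6,7,8,8a-octahydronaphthalene-1-carboxylate
Conditions: iBu2AlH (2.2 equiv), CH2Cl2, −78 °C; Rochelle salt work-up
Reagents that add atoms: none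
Why: 1,2-Reduction of the unhindered conjugated ethyl ester should be much faster than attack on the C18 methyl ester, which sits on the quaternary C4.

Step 12
Reactants: 21 E-allylic alcohol
Product: 22 methyl (1R,5S,6R,8aR)-5-{2-[(2S,3S)-3-(hydroxymethyl)-2-methyloxiran-2-yl]ethyl}-1,5,6-trimethyl-1,2,3,5,6,7,8,8a-octahydronaphthalene-1-carboxylate
Conditions: Ti(OiPr)4 (10 mol %), L-(+)-diethyl tartrate (12 mol %), tBuOOH, 4 Å MS, CH2Cl2, −20 °C
Reagents that add atoms: tert-butyl hydroperoxide, CC(C)(C)OO
Why: Sharpless asymmetric epoxidation should deliver oxygen to one face of the geraniol-type E-allylic alcohol under reagent control (13S,14S), and the isolated C1=C10 alkene is not a substrate for the titanium–tartrate system.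

Step 13
Reactants: 22 (13S,14S)-epoxy alcohol
Product: 24 methyl (1R,5S,6R,8aR)-5-[(3S,4R)-3,4,5-trihydroxy-3-methylpentyl]-1,5,6-trimethyl-1,2,3,5,6,7,8,8a-octahydronaphthalene-1-carboxylate, via terminal epoxide 23 (not isolated)
Conditions: NaOH (0.5 M aq.), tBuOH, 75 °C
Reagents that add atoms: water, O
Why: Payne rearrangement: the C15 alkoxide opens the epoxide at C14 with inversion (the C13–O bond is retained) and hydroxide then opens the terminal epoxide at the primary C15, which should give the 13S,14R triol; the C18 ester on the quaternary carbon should resist saponification.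

Step 14
Reactants: 24 (13S,14R)-triol
Product: 25 methyl (1R,5S,6R,8aR)-5-[(3S,4R)-4,5-diacetoxy-3-hydroxy-3-methylpentyl]-1,5,6-trimethyl-1,2,3,5,6,7,8,8a-octahydronaphthalene-1-carboxylate (target)
Conditions: Ac2O, pyridine, 25 °C
Reagents that add atoms: acetic anhydride, CC(=O)OC(C)=O
Why: Acetylation without a nucleophilic catalyst should esterify the primary C15 and secondary C14 hydroxyl groups and leave the tertiary C13 hydroxyl group free.

**Compound list**
1 | 2-methylcyclohex-2-en-1-one | CC1=CCCCC1=O | starting material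
2 | dimethylaluminium (3R)-2,3-dimethylcyclohex-1-en-1-olate | C[Al](C)OC1=C(C)[C@H](C)CCC1 | intermediate
3 | trimethyl{[(3R)-2,3-dimethylcyclohex-1-en-1-yl]oxy}silane | C[Si](C)(C)OC1=C(C)[C@H](C)CCC1 | intermediate
4 | but-3-en-2-one | C=CC(C)=O | starting material
5 | (2S,3R)-2,3-dimethyl-2-(3-oxobutyl)cyclohexan-1-one | O=C1CCC[C@@H](C)[C@]1(C)CCC(C)=O | intermediate
6 | (2S,3R)-2,3-dimethyl-2-[2-(2-methyl-1,3-dioxolan-2-yl)ethyl]cyclohexan-1-one | O=C1CCC[C@@H](C)[C@]1(C)CCC2(C)OCCO2 | intermediate
7 | lithium enolate of 6 (C10=C5) | [Li]OC1=CCC[C@@H](C)[C@]1(C)CCC2(C)OCCO2 | intermediate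
8 | tert-butyl({(5R,6S)-5,6-dimethyl-6-[2-(2-methyl-1,3-dioxolan-2-yl)ethyl]cyclohex-1-en-1-yl}oxy)dimethylsilane | CC(C)(C)[Si](C)(C)OC1=CCC[C@@H](C)[C@]1(C)CCC2(C)OCCO2 | intermediate
9 | glycine methyl ester hydrochloride | COC(=O)CN.Cl | starting material
10 | methyl diazoacetate | COC(=O)C=[N+]=[N-] | intermediate
11 | methyl (2S,3R)-1-(tert-butyldimethylsilyloxy)-2,3-dimethyl-2-[2-(2-methyl-1,3-dioxolan-2-yl)ethyl]bicyclo[4.1.0]heptane-7-carboxylate, cyclopropane anti to the C2 methyl group, C7 epimers | COC(=O)C1[C@@H]2CC[C@@H](C)[C@](C)(CCC3(C)OCCO3)[C@]12O[Si](C)(C)C(C)(C)C | intermediate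
12 | lithium ester enolate of 11 | COC(O[Li])=C1[C@@H]2CC[C@@H](C)[C@](C)(CCC3(C)OCCO3)[C@]12O[Si](C)(C)C(C)(C)C | intermediate
13 | methyl 1-(tert-butyldimethylsilyloxy)-2,3,7-trimethyl-2-[2-(2-methyl-1,3-dioxolan-2-yl)ethyl]bicyclo[4.1.0]heptane-7-carboxylate (ring-B centres as in 11, C7 configuration immaterial) | COC(=O)C1(C)[C@@H]2CC[C@@H](C)[C@](C)(CCC3(C)OCCO3)[C@]12O[Si](C)(C)C(C)(C)C | intermediate
14 | cyclopropyltriphenylphosphonium bromide | [Br-].c1ccccc1[P+](c1ccccc1)(c1ccccc1)C1CC1 | starting material
15 | caesium ester enolate (ring-opened, C10 ketone free, C5 as in target) | COC([O-])=C(C)[C@@H]1CC[C@@H](C)[C@](C)(CCC2(C)OCCO2)C1=O.[Cs+] | intermediate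
16 | keto phosphorus ylide (C4 quaternary, C1 ylide carbon) | COC(=O)[C@](C)(CCC=P(c1ccccc1)(c1ccccc1)c1ccccc1)[C@@H]1CC[C@@H](C)[C@](C)(CCC2(C)OCCO2)C1=O | intermediate
17 | methyl (1R,5S,6R,8aR)-1,5,6-trimethyl-5-[2-(2-methyl-1,3-dioxolan-2-yl)ethyl]-1,2,3,5,6,7,8,8a-octahydronaphthalene-1-carboxylate | COC(=O)[C@]1(C)CCC=C2[C@H]1CC[C@@H](C)[C@]2(C)CCC3(C)OCCO3 | intermediate
18 | methyl (1R,5S,6R,8aR)-1,5,6-trimethyl-5-(3-oxobutyl)-1,2,3,5,6,7,8,8a-octahydronaphthalene-1-carboxylate | COC(=O)[C@]1(C)CCC=C2[C@H]1CC[C@@H](C)[C@]2(C)CCC(C)=O | intermediate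
19 | triethyl phosphonoacetate | CCOC(=O)CP(=O)(OCC)OCC | starting material
20 | methyl (1R,5S,6R,8aR)-5-[(3E)-5-ethoxy-3-methyl-5-oxopent-3-en-1-yl]-1,5,6-trimethyl-1,2,3,5,6,7,8,8a-octahydronaphthalene-1-carboxylate | COC(=O)[C@]1(C)CCC=C2[C@H]1CC[C@@H](C)[C@]2(C)CC/C(C)=C/C(=O)OCC | intermediate
21 | methyl (1R,5S,6R,8aR)-5-[(3E)-5-hydroxy-3-methylpent-3-en-1-yl]-1,5,6-trimethyl-1,2,3,5,6,7,8,8a-octahydronaphthalene-1-carboxylate | COC(=O)[C@]1(C)CCC=C2[C@H]1CC[C@@H](C)[C@]2(C)CC/C(C)=C/CO | intermediate
22 | methyl (1R,5S,6R,8aR)-5-{2-[(2S,3S)-3-(hydroxymethyl)-2-methyloxiran-2-yl]ethyl}-1,5,6-trimethyl-1,2,3,5,6,7,8,8a-octahydronaphthalene-1-carboxylate | COC(=O)[C@]1(C)CCC=C2[C@H]1CC[C@@H](C)[C@]2(C)CC[C@]3(C)O[C@H]3CO | intermediate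
23 | methyl (1R,5S,6R,8aR)-5-{(3S)-3-hydroxy-3-[(2R)-oxiran-2-yl]butyl}-1,5,6-trimethyl-1,2,3,5,6,7,8,8a-octahydronaphthalene-1-carboxylate | COC(=O)[C@]1(C)CCC=C2[C@H]1CC[C@@H](C)[C@]2(C)CC[C@](C)(O)[C@@H]3OC3 | intermediate
24 | methyl (1R,5S,6R,8aR)-5-[(3S,4R)-3,4,5-trihydroxy-3-methylpentyl]-1,5,6-trimethyl-1,2,3,5,6,7,8,8a-octahydronaphthalene-1-carboxylate | COC(=O)[C@]1(C)CCC=C2[C@H]1CC[C@@H](C)[C@]2(C)CC[C@](C)(O)[C@@H](CO)O | intermediate
25 | methyl (1R,5S,6R,8aR)-5-[(3S,4R)-4,5-diacetoxy-3-hydroxy-3-methylpentyl]-1,5,6-trimethyl-1,2,3,5,6,7,8,8a-octahydronaphthalene-1-carboxylate | COC(=O)[C@]1(C)CCC=C2[C@H]1CC[C@@H](C)[C@]2(C)CC[C@](C)(O)[C@@H](COC(C)=O)OC(C)=O | target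

**Totals**
Total steps: 14. Longest linear sequence: 13 (steps 1–4 and 6–14; step 5 is a side branch).

**Steps most likely to fail**

1. Step 8 (Proposed new method). Proton transfer from the α-C–H of the phosphonium salt (or from traces of water) to the naked ester enolate may outrun the homo-Michael ring opening, so that only the protonated keto ester is formed. Attack on the wrong enolate face would give the C4 epimer. Fallback with known chemistry, setting out from 13 and returning at 17: fluoride-induced ring opening of 13 in the presence of acrolein (CsF, DMF) would trap the ester enolate by Michael addition as the keto aldehyde F1. An intramolecular McMurry coupling of the aldehyde and the C10 ketone of F1 (TiCl3(DME)1.5, Zn–Cu couple, DME, reflux, high dilution; low-valent titanium) would then close C1=C10 and give 17.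

2. Step 7. Deprotonation of the congested cyclopropane C–H between two fully substituted ring carbons may be incomplete, or the lithium enolate may decompose by ring cleavage before methylation. Fallback, setting out from 8 and returning at 13: the methyl group would be brought in with the carbene instead of by enolate alkylation. Rhodium-catalysed cyclopropanation of silyl enol ether 8 with methyl 2-diazopropanoate (Rh2(O2CCPh3)4, CH2Cl2, −78 °C, the bulky carboxylate suppressing β-hydride migration) would give 13 directly; this fallback makes no compound outside the list (F0).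

3. Step 13. Hydroxide may attack the unrearranged trisubstituted epoxide, or prolonged heating may begin to saponify the C18 ester, so that the triol is formed as a mixture or with loss of the ester. Fallback, setting out from 21 and returning at 24: epoxidation of 21 with D-(−)-diethyl tartrate (Ti(OiPr)4, tBuOOH, 4 Å MS, CH2Cl2, −20 °C) would give the (13R,14R)-epoxy alcohol F2. Acid-catalysed hydrolysis (HClO4 cat., THF/H2O, 0 °C) should open it at the tertiary C13 with inversion and leave C14 untouched, which gives the same 13S,14R triol 24.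

Further compounds
F1 | step 8 | methyl (2R)-2-methyl-5-oxo-2-{(1S,3S,4R)-3,4-dimethyl-3-[2-(2-methyl-1,3-dioxolan-2-yl)ethyl]-2-oxocyclohexyl}pentanoate (keto aldehyde) | COC(=O)[C@](C)(CCC=O)[C@@H]1CC[C@@H](C)[C@](C)(CCC2(C)OCCO2)C1=O
F0 | step 7 | none | none
F2 | step 13 | methyl (1R,5S,6R,8aR)-5-{2-[(2R,3R)-3-(hydroxymethyl)-2-methyloxiran-2-yl]ethyl}-1,5,6-trimethyl-1,2,3,5,6,7,8,8a-octahydronaphthalene-1-carboxylate | COC(=O)[C@]1(C)CCC=C2[C@H]1CC[C@@H](C)[C@]2(C)CC[C@@]3(C)O[C@@H]3CO
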